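The route rests on cutting ring C (the dihydropyran of the chroman) at C4–C3 and O1–C2: its C3–C2(CH3)2 unit is intact isobutene, and C4 with O1 on the adjacent ring-A carbons C4a/C8a is an ortho-quinone methide. One operation, a three-component Mannich/elimination/hetero-Diels–Alder sequence of a phenol, formaldehyde and isobutene, forms both bonds and the whole ring. The precursor is the symmetric 3,5-bis(methoxymethoxy)phenol, whose single free hydroxyl dictates which oxygen closes. Directed lithiation between the two MOM ethers then places the acetyl group, and Claisen–Schmidt condensation with a prenylated isovanillin-type aldehyde, chemoselective hydrogenation and deprotection complete the dihydrochalcone.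

Key step: step 2

Remark: the target has no stereocentre and its only alkene carries two identical methyl groups, so no stereochemical element has to be set; paraformaldehyde is written as formaldehyde.

Step 1
Reactants: 1 phloroglucinol
Product: 2 3,5-bis(methoxymethoxy)phenol
Conditions: MOMCl (2.0 equiv), i-Pr2NEt (2.2 equiv), DMF, 0 °C to rt; chromatography
Reagents that add atoms: chloromethyl methyl ether, COCCl
Why: Williamson-type O-alkylation of the threefold-symmetric triol under statistical control can give only one bis-ether constitution, which should be separable from the mono- and tris-ethers (the mono-ether can be resubmitted).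

Step 2
Reactants: 2 3,5-bis(methoxymethoxy)phenol, 3 isobutene
Product: 6 5,7-bis(methoxymethoxy)-2,2-dimethylchroman, via Mannich base 4 (not isolated), via ortho-quinone methide 5 (not isolated)
Conditions: (CH2O)n (1.1 equiv), Bu2NH (0.5 equiv), isobutene (ca. 20 equiv, condensed in), toluene, steel autoclave, 80 °C then 160 °C
Reagents that add atoms: paraformaldehyde (as formaldehyde), C=O
Why: Dibutylamine and formaldehyde aminomethylate the phenol ortho to its only hydroxyl (Mannich reaction), and at 160 °C Mannich base 4 loses the amine by 1,4-elimination to give ortho-quinone methide 5, which isobutene traps in an inverse-electron-demand oxa-Diels–Alder reaction that forms C4–C3 and O1–C2 together. The closest known reaction type is the thermal three-component chroman synthesis from a phenol, formaldehyde and an alkene, long used for 2,2-dialkylchromans. Ring C is closed as a six-membered ring by a [4+2] cycloaddition (oxadiene C4=C4a–C8a=O1 plus the alkene), asynchronous, with the C–C bond leading and carbocation character at C2. No stereocentre is formed. The step needs ortho over para aminomethylation, a single annulation and one orientation of the alkene: the hydrogen-bonded Mannich transition state and the two OMOM groups flanking the para carbon secure the first, the single free hydroxyl of the symmetric phenol (both ortho carbons equivalent, no phenol left in the product) secures the second, and the polarity of 5 (electrophilic methylene, nucleophilic CH2 terminus of isobutene) places the gem-dimethyl carbon on oxygen. Capture of 5 by unreacted phenol should be held back by the large excess of isobutene.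

Step 3
Reactants: 6 5,7-bis(methoxymethoxy)-2,2-dimethylchroman
Product: 8 1-[5,7-bis(methoxymethoxy)-2,2-dimethylchroman-6-yl]ethanone, via aryllithium 7 (not isolated)
Conditions: n-BuLi (1.2 equiv), THF, 0 °C; then MeC(O)N(OMe)Me, −78 °C to rt; H2O
Reagents that add atoms: N-methoxy-N-methylacetamide, CC(=O)N(C)OC
Why: Directed ortho-metalation: C6–H lies between two chelating OMOM groups, so n-BuLi should deprotonate it in preference to C8–H (one OMOM and the ring ether), and the aryllithium adds once to the N-methoxy-N-methylamide through a chelated tetrahedral adduct that collapses to the methyl ketone only on work-up (Weinreb ketone synthesis).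

Step 4
Reactants: 9 3-bromo-4,5-dihydroxybenzaldehyde
Product: 10 3-bromo-5-hydroxy-4-methoxybenzaldehyde
Conditions: MeI (1.1 equiv), Li2CO3 (1.2 equiv), DMF, 40 °C
Reagents that add atoms: iodomethane, CI
Why: The 4-OH, para to the formyl group and ortho to bromine, is by far the more acidic phenol, so the weak base Li2CO3 should ionise and methylate it selectively (regioselective Williamson etherification).

Step 5
Reactants: 10 3-bromo-5-hydroxy-4-methoxybenzaldehyde
Product: 11 3-hydroxy-4-methoxy-5-(3-methylbut-2-en-1-yl)benzaldehyde
Conditions: Bu3SnCH2CH=CMe2 (1.3 equiv), Pd(PPh3)4 (5 mol%), DMF, 100 °C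
Reagents that add atoms: tributyl(3-methylbut-2-en-1-yl)stannane, CC(C)=CC[Sn](CCCC)(CCCC)CCCC
Why: Stille coupling: oxidative addition of the aryl bromide to zerovalent palladium, transmetalation of the prenyl group and reductive elimination at the less substituted terminus of the allyl ligand should give the linear prenyl arene, with the free phenol and the aldehyde tolerated.

Step 6
Reactants: 8 1-[5,7-bis(methoxymethoxy)-2,2-dimethylchroman-6-yl]ethanone, 11 3-hydroxy-4-methoxy-5-(3-methylbut-2-en-1-yl)benzaldehyde
Product: 12 (E)-1-[5,7-bis(methoxymethoxy)-2,2-dimethylchroman-6-yl]-3-[3-hydroxy-4-methoxy-5-(3-methylbut-2-en-1-yl)phenyl]prop-2-en-1-one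
Conditions: KOH (excess, 50% aq), EtOH, rt; then cold dilute AcOH to pH 6
Reagents that add atoms: none
Why: Claisen–Schmidt aldol condensation of the methyl ketone enolate with the non-enolisable aldehyde, followed by E1cB dehydration, should give the E-enone; both ortho oxygens of ring A are ethers, so no flavanone can form by oxa-Michael closure.

Step 7
Reactants: 12 (E)-chalcone
Product: 13 1-[5,7-bis(methoxymethoxy)-2,2-dimethylchroman-6-yl]-3-[3-hydroxy-4-methoxy-5-(3-methylbut-2-en-1-yl)phenyl]propan-1-one
Conditions: H2 (3 atm), RhCl(PPh3)3 (5 mol%), benzene/EtOH 1:1, rt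
Reagents that add atoms: none
Why: Homogeneous hydrogenation with RhCl(PPh3)3 is highly sensitive to alkene substitution, so the 1,2-disubstituted enone C=C should be saturated while the trisubstituted prenyl alkene, the ketone and the MOM acetals stay untouched.

Step 8
Reactants: 13 bis-MOM dihydrochalcone
Product: 14 1-(5,7-dihydroxy-2,2-dimethylchroman-6-yl)-3-[3-hydroxy-4-methoxy-5-(3-methylbut-2-en-1-yl)phenyl]propan-1-one (target)
Conditions: 3 M aq HCl/MeOH 1:5, 45 °C
Reagents that add atoms: none
Why: Acid-catalysed methanolysis of the two MOM acetals (helped by the ortho carbonyl) frees the two phenols; the prenyl group on ring B is flanked by OMe and has no ortho hydroxyl, so no acid-induced cyclisation can occur, and ring C is stable to dilute protic acid.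

Compound list
1 | phloroglucinol (benzene-1,3,5-triol) | Oc1cc(O)cc(O)c1 | starting material
2 | 3,5-bis(methoxymethoxy)phenol | COCOc1cc(O)cc(OCOC)c1 | intermediate
3 | isobutene (2-methylpropene) | CC(C)=C | starting material
4 | 2-[(dibutylamino)methyl]-3,5-bis(methoxymethoxy)phenol (Mannich base) | CCCCN(CCCC)Cc1c(O)cc(OCOC)cc1OCOC | intermediate
5 | 3,5-bis(methoxymethoxy)-6-methylidenecyclohexa-2,4-dien-1-one (ortho-quinone methide) | C=C1C(=O)C=C(OCOC)C=C1OCOC | intermediate
6 | 5,7-bis(methoxymethoxy)-2,2-dimethylchroman | COCOc1cc(OCOC)c2c(c1)OC(C)(C)CC2 | intermediate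
7 | [5,7-bis(methoxymethoxy)-2,2-dimethylchroman-6-yl]lithium | [Li]c1c(OCOC)cc2c(c1OCOC)CCC(C)(C)O2 | intermediate
8 | 1-[5,7-bis(methoxymethoxy)-2,2-dimethylchroman-6-yl]ethanone | CC(=O)c1c(OCOC)cc2c(c1OCOC)CCC(C)(C)O2 | intermediate
9 | 3-bromo-4,5-dihydroxybenzaldehyde | O=Cc1cc(O)c(O)c(Br)c1 | starting material
10 | 3-bromo-5-hydroxy-4-methoxybenzaldehyde | COc1c(O)cc(C=O)cc1Br | intermediate
11 | 3-hydroxy-4-methoxy-5-(3-methylbut-2-en-1-yl)benzaldehyde | COc1c(O)cc(C=O)cc1CC=C(C)C | intermediate
12 | (E)-1-[5,7-bis(methoxymethoxy)-2,2-dimethylchroman-6-yl]-3-[3-hydroxy-4-methoxy-5-(3-methylbut-2-en-1-yl)phenyl]prop-2-en-1-one | COc1c(O)cc(/C=C/C(=O)c2c(OCOC)cc3c(c2OCOC)CCC(C)(C)O3)cc1CC=C(C)C | intermediate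
13 | 1-[5,7-bis(methoxymethoxy)-2,2-dimethylchroman-6-yl]-3-[3-hydroxy-4-methoxy-5-(3-methylbut-2-en-1-yl)phenyl]propan-1-one | COc1c(O)cc(CCC(=O)c2c(OCOC)cc3c(c2OCOC)CCC(C)(C)O3)cc1CC=C(C)C | intermediate
14 | 1-(5,7-dihydroxy-2,2-dimethylchroman-6-yl)-3-[3-hydroxy-4-methoxy-5-(3-methylbut-2-en-1-yl)phenyl]propan-1-one | COc1c(O)cc(CCC(=O)c2c(O)cc3c(c2O)CCC(C)(C)O3)cc1CC=C(C)C | target

Total step count: 8
Longest linear sequence: 6 steps (steps 1, 2, 3, 6, 7, 8); steps 4 and 5 form the second branch, joined in step 6.

Steps most likely to fail

Step 2. Aminomethylation at both ortho carbons and capture of the quinone methide by unreacted phenol may outrun the cycloaddition to a gaseous, unactivated alkene. The fallback sets out from 2 and uses an isolated, strictly ortho quinone methide precursor. Magnesium-mediated ortho-formylation (MgCl2, Et3N, (CH2O)n, MeCN, reflux) should give 2-hydroxy-4,6-bis(methoxymethoxy)benzaldehyde F1. NaBH4 in MeOH at 0 °C should reduce it to 2-(hydroxymethyl)-3,5-bis(methoxymethoxy)phenol F2. Heating F2 at high dilution with a large excess of isobutene 3 (toluene, autoclave, 170 °C) should dehydrate it to the same quinone methide 5, now in the absence of amine, formaldehyde and free 2, and the cycloaddition returns to the route at 6.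

Step 3. Lithiation at C8, between the ring oxygen and one OMOM group, may compete with lithiation at C6, and the hindered aryllithium may enolise the amide instead of adding. The fallback sets out from 2 and moves the acylation in front of the annulation, where the arene is still symmetric. TIPSCl and imidazole in DMF should give [3,5-bis(methoxymethoxy)phenoxy]tri(propan-2-yl)silane F3. The bulky silyl ether shields its own ortho positions, so n-BuLi (THF, 0 °C) can only metalate the carbon between the two OMOM groups, giving [2,6-bis(methoxymethoxy)-4-(triisopropylsilyloxy)phenyl]lithium F4. With N-methoxy-N-methylacetamide this should give 1-[2,6-bis(methoxymethoxy)-4-(triisopropylsilyloxy)phenyl]ethanone F5, and Bu4NF in THF frees 1-[4-hydroxy-2,6-bis(methoxymethoxy)phenyl]ethanone F6. Under the conditions of step 2, F6 has its only free hydroxyl para to the acetyl group. It should pass through 1-{3-[(dibutylamino)methyl]-4-hydroxy-2,6-bis(methoxymethoxy)phenyl}ethanone F7 and 4-acetyl-3,5-bis(methoxymethoxy)-6-methylidenecyclohexa-2,4-dien-1-one F8, and close with isobutene 3 directly to 8, where the route is rejoined.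

Step 5. Allylic transposition during transmetalation may attach the side chain through its tertiary carbon, and oxidative addition to the electron-rich, ortho-substituted aryl bromide may be sluggish. The fallback sets out from 10. Stille coupling with allyltributylstannane (Pd(PPh3)4, DMF, 90 °C), which has no regiochemical ambiguity, should give 3-hydroxy-4-methoxy-5-(prop-2-en-1-yl)benzaldehyde F9. Cross-metathesis with 2-methylbut-2-ene (co-solvent, second-generation Grubbs catalyst RuCl2(=CHPh)(H2IMes)(PCy3), CH2Cl2, 40 °C) should convert the allyl into the prenyl group and return to the route at 11.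

Further compounds
F1 | step 2 | 2-hydroxy-4,6-bis(methoxymethoxy)benzaldehyde | O=Cc1c(O)cc(OCOC)cc1OCOC
F2 | step 2 | 2-(hydroxymethyl)-3,5-bis(methoxymethoxy)phenol | OCc1c(O)cc(OCOC)cc1OCOC
F3 | step 3 | [3,5-bis(methoxymethoxy)phenoxy]tri(propan-2-yl)silane | COCOc1cc(OCOC)cc(O[Si](C(C)C)(C(C)C)C(C)C)c1
F4 | step 3 | [2,6-bis(methoxymethoxy)-4-(triisopropylsilyloxy)phenyl]lithium | [Li]c1c(OCOC)cc(O[Si](C(C)C)(C(C)C)C(C)C)cc1OCOC
F5 | step 3 | 1-[2,6-bis(methoxymethoxy)-4-(triisopropylsilyloxy)phenyl]ethanone | CC(=O)c1c(OCOC)cc(O[Si](C(C)C)(C(C)C)C(C)C)cc1OCOC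
F6 | step 3 | 1-[4-hydroxy-2,6-bis(methoxymethoxy)phenyl]ethanone | CC(=O)c1c(OCOC)cc(O)cc1OCOC
F7 | step 3 | 1-{3-[(dibutylamino)methyl]-4-hydroxy-2,6-bis(methoxymethoxy)phenyl}ethanone | CCCCN(CCCC)Cc1c(O)cc(OCOC)c(C(C)=O)c1OCOC
F8 | step 3 | 4-acetyl-3,5-bis(methoxymethoxy)-6-methylidenecyclohexa-2,4-dien-1-one | C=C1C(=O)C=C(OCOC)C(C(C)=O)=C1OCOC
F9 | step 5 | 3-hydroxy-4-methoxy-5-(prop-2-en-1-yl)benzaldehyde | COc1c(O)cc(C=O)cc1CC=C
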